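## Retrosynthetic overview

1. Lactone last: the trans-fused α-methylene-γ-butyrolactone comes from a trans-2-ethynylcyclohexanol unit and CO (palladium-catalysed carbonylative lactonization).
2. Side chain: the C(sp3)–C(sp2) bond comes from a cyclohexenyl triflate and an enantioenriched secondary alkyltrifluoroborate (new stereospecific Suzuki–Miyaura step).
3. Cyclohexene: the enol triflate and allylic alcohol come from a β-keto ester, made by one-carbon ring expansion of a 2-acetoxycyclopentanone with ethyl diazoacetate (key step).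
4. Cyclopentanone stereotriad: from (R)-4-hydroxycyclopentenone by trans conjugate alkynylation, Rubottom oxidation and Mitsunobu inversion.
5. Ring order: five-membered carbocycle (chiral pool), then six-membered carbocycle (ring expansion), then the lactone (last step).

Assumption: the SMILES is read as drawn, i.e. a trans-fused lactone (3aS,7aR), the 4-acetoxy group cis to the C3a–C3 bond (4S), and an S side-chain centre.

## Route

Step 1
Reactants: 1 (4R)-4-hydroxycyclopent-2-en-1-one
Product: 2 (4R)-4-[(tert-butyldimethylsilyl)oxy]cyclopent-2-en-1-one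
Conditions: TBSCl, imidazole, DMF, 0 °C to rt
Reagents that add atoms: tert-butyl(chloro)dimethylsilane, CC(C)(C)[Si](C)(C)Cl
Why: Silyl ether formation leaves the R carbinol centre untouched and installs the bulky group that directs the next step.

Step 2
Reactants: 2 (4R)-4-[(tert-butyldimethylsilyl)oxy]cyclopent-2-en-1-one; 3 lithium (trimethylsilyl)acetylide
Product: 6 (2R,3R,4R)-4-[(tert-butyldimethylsilyl)oxy]-2-hydroxy-3-[(trimethylsilyl)ethynyl]cyclopentan-1-one, via bromo[(trimethylsilyl)ethynyl]zinc 4 (not isolated), via trimethylsilyl enol ether 5 (not isolated)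
Conditions: 3, ZnBr2, THF, 0 °C; then 2, Me3SiOTf, Et2O, −40 °C; then mCPBA, NaHCO3, CH2Cl2, −20 °C; aq. citric acid work-up
Reagents that add atoms: mCPBA, O=C(OO)c1cccc(Cl)c1 (new oxygen of 6); ZnBr2, [Zn+2].[Br-].[Br-] (Zn and Br of 4); Me3SiOTf, C[Si](C)(C)OS(=O)(=O)C(F)(F)F (silyl group of 5)
Why: Silyl triflate-promoted conjugate alkynylation by the alkynylzinc reagent occurs anti to the silyloxy group (3,4-trans), and Rubottom oxidation of the resulting silyl enol ether occurs anti to the new alkynyl group, giving the all-trans hydroxy ketone.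

Step 3
Reactants: 6 (2R,3R,4R)-4-[(tert-butyldimethylsilyl)oxy]-2-hydroxy-3-[(trimethylsilyl)ethynyl]cyclopentan-1-one
Product: 7 (1S,2R,3R)-3-[(tert-butyldimethylsilyl)oxy]-5-oxo-2-[(trimethylsilyl)ethynyl]cyclopentyl acetate
Conditions: AcOH, PPh3, DIAD, THF, 0 °C to rt
Reagents that add atoms: acetic acid, CC(=O)O
Why: Mitsunobu esterification displaces the activated α-keto carbinol oxygen by acetate with inversion (SN2 aided by the adjacent carbonyl; anti-elimination is blocked because the only β-hydrogen is syn to the leaving group), which puts the acetoxy group cis to the alkyne.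

Step 4
Reactants: 7 (1S,2R,3R)-3-[(tert-butyldimethylsilyl)oxy]-5-oxo-2-[(trimethylsilyl)ethynyl]cyclopentyl acetate; 8 ethyl diazoacetate
Product: 9 ethyl (3S,4R,5R)-3-(acetyloxy)-5-[(tert-butyldimethylsilyl)oxy]-2-oxo-4-[(trimethylsilyl)ethynyl]cyclohexane-1-carboxylate (C1 epimers and enol)
Conditions: BF3·OEt2, CH2Cl2, −40 to 0 °C
Reagents that add atoms: none
Why: In this Lewis acid-promoted diazoacetate homologation (Tiffeneau–Demjanov-type ring expansion) the diazo carbon adds to the activated ketone and the unsubstituted α-CH2 migrates to it with loss of N2, because the electron-poor acetoxy-bearing α-carbon migrates poorly; the three stereocentres are not involved.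

Step 5
Reactants: 9 ethyl (3S,4R,5R)-3-(acetyloxy)-5-[(tert-butyldimethylsilyl)oxy]-2-oxo-4-[(trimethylsilyl)ethynyl]cyclohexane-1-carboxylate
Product: 10 ethyl (3S,4R,5R)-3-(acetyloxy)-5-[(tert-butyldimethylsilyl)oxy]-2-[(trifluoromethanesulfonyl)oxy]-4-[(trimethylsilyl)ethynyl]cyclohex-1-ene-1-carboxylate
Conditions: Tf2O, i-Pr2NEt, CH2Cl2, −78 °C
Reagents that add atoms: trifluoromethanesulfonic anhydride, O=S(=O)(OS(=O)(=O)C(F)(F)F)C(F)(F)F
Why: The β-keto ester enolises only towards the ester carbon, so O-sulfonylation gives the ester-conjugated enol triflate and removes the epimeric C1 centre.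

Step 6
Reactants: 10 ethyl (3S,4R,5R)-3-(acetyloxy)-5-[(tert-butyldimethylsilyl)oxy]-2-[(trifluoromethanesulfonyl)oxy]-4-[(trimethylsilyl)ethynyl]cyclohex-1-ene-1-carboxylate
Product: 11 (4R,5R,6S)-4-[(tert-butyldimethylsilyl)oxy]-6-hydroxy-2-(hydroxymethyl)-5-[(trimethylsilyl)ethynyl]cyclohex-1-en-1-yl trifluoromethanesulfonate
Conditions: i-Bu2AlH, CH2Cl2, −78 °C; Rochelle salt work-up
Reagents that add atoms: none
Why: Hydride reduction (DIBAL-H) converts the conjugated ester into the primary allylic alcohol and cleaves the acetate, while the alkenyl triflate, silyl ether and silylalkyne are inert at −78 °C; no stereocentre changes.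

Step 7
Reactants: 11 (4R,5R,6S)-4-[(tert-butyldimethylsilyl)oxy]-6-hydroxy-2-(hydroxymethyl)-5-[(trimethylsilyl)ethynyl]cyclohex-1-en-1-yl trifluoromethanesulfonate
Product: 12 [(3S,4R,5R)-5-[(tert-butyldimethylsilyl)oxy]-3-hydroxy-2-[(trifluoromethanesulfonyl)oxy]-4-[(trimethylsilyl)ethynyl]cyclohex-1-en-1-yl]methyl 2-methylprop-2-enoate
Conditions: methacryloyl chloride (1.05 equiv), Et3N, CH2Cl2, −78 to −40 °C
Reagents that add atoms: methacryloyl chloride, C=C(C)C(=O)Cl
Why: Acylation is selective for the unhindered primary allylic alcohol over the secondary alcohol flanked by the triflate-bearing and alkynyl-bearing carbons.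

Step 8
Reactants: 13 pent-4-en-1-ol
Product: 14 (4R)-4-(4,4,5,5-tetramethyl-1,3,2-dioxaborolan-2-yl)pentan-1-ol
Conditions: B2pin2, CuCl (5 mol %), bulky C2-symmetric chiral imidazolinium carbene precursor (6 mol %, antipode giving R), NaOt-Bu (20 mol %), MeOH, THF, rt
Reagents that add atoms: bis(pinacolato)diboron, CC1(C)OB(OC1(C)C)B1OC(C)(C)C(C)(C)O1
Why: In this copper-catalysed enantioselective Markovnikov protoboration the ligand-bound Cu–Bpin adds across the terminal alkene with boron at the internal carbon, the chiral carbene ligand fixing the R C–B centre, and methanol protonates the primary C–Cu bond.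

Step 9
Reactants: 14 (4R)-4-(4,4,5,5-tetramethyl-1,3,2-dioxaborolan-2-yl)pentan-1-ol
Product: 15 potassium trifluoro[(2R)-5-hydroxypentan-2-yl]borate
Conditions: KHF2, MeOH/H2O, rt
Reagents that add atoms: potassium hydrogen difluoride, [K+].F.[F-]
Why: Fluoride exchange at boron gives the bench-stable trifluoroborate used for stereospecific transmetalation, with no change at carbon.

Step 10
Reactants: 12 [(3S,4R,5R)-5-[(tert-butyldimethylsilyl)oxy]-3-hydroxy-2-[(trifluoromethanesulfonyl)oxy]-4-[(trimethylsilyl)ethynyl]cyclohex-1-en-1-yl]methyl 2-methylprop-2-enoate; 15 potassium trifluoro[(2R)-5-hydroxypentan-2-yl]borate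
Product: 16 [(3S,4R,5R)-5-[(tert-butyldimethylsilyl)oxy]-3-hydroxy-2-[(2S)-5-hydroxypentan-2-yl]-4-[(trimethylsilyl)ethynyl]cyclohex-1-en-1-yl]methyl 2-methylprop-2-enoate
Conditions: Pd(P(t-Bu)3)2 (10 mol %), K2CO3, toluene/H2O (2:1), BHT (cat.), 70 °C
Reagents that add atoms: none
Why: Proposed new method: a stereoinvertive Suzuki–Miyaura coupling of an unactivated enantioenriched secondary alkyltrifluoroborate with a tetrasubstituted cycloalkenyl triflate, in which oxidative addition to monoligated zerovalent palladium gives a cationic alkenylpalladium species that takes the alkyl group from the hydrolysed boronate by open back-side (SE2) transmetalation, so the R boron reagent gives the S centre, while bulky electron-rich P(t-Bu)3 makes reductive elimination faster than β-hydride elimination and chain walking; the closest known reaction type is the stereospecific invertive palladium/P(t-Bu)3 coupling of such secondary alkyltrifluoroborates with aryl chlorides.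

Step 11
Reactants: 16 [(3S,4R,5R)-5-[(tert-butyldimethylsilyl)oxy]-3-hydroxy-2-[(2S)-5-hydroxypentan-2-yl]-4-[(trimethylsilyl)ethynyl]cyclohex-1-en-1-yl]methyl 2-methylprop-2-enoate
Product: 17 [(3S,4R,5R)-3-(acetyloxy)-2-[(2S)-5-(acetyloxy)pentan-2-yl]-5-[(tert-butyldimethylsilyl)oxy]-4-[(trimethylsilyl)ethynyl]cyclohex-1-en-1-yl]methyl 2-methylprop-2-enoate
Conditions: Ac2O, pyridine, DMAP (cat.), CH2Cl2, 0 °C to rt
Reagents that add atoms: acetic anhydride, CC(=O)OC(C)=O
Why: DMAP-catalysed acetylation esterifies both free hydroxyls (primary and allylic secondary) without touching any stereocentre.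

Step 12
Reactants: 17 [(3S,4R,5R)-3-(acetyloxy)-2-[(2S)-5-(acetyloxy)pentan-2-yl]-5-[(tert-butyldimethylsilyl)oxy]-4-[(trimethylsilyl)ethynyl]cyclohex-1-en-1-yl]methyl 2-methylprop-2-enoate
Product: 18 [(3S,4S,5R)-3-(acetyloxy)-2-[(2S)-5-(acetyloxy)pentan-2-yl]-4-ethynyl-5-hydroxycyclohex-1-en-1-yl]methyl 2-methylprop-2-enoate
Conditions: Bu4NF, AcOH, THF, 0 °C to rt
Reagents that add atoms: none
Why: Acetic acid-buffered fluoride desilylation frees the secondary alcohol and the terminal alkyne while the three esters survive; the 4-descriptor changes from R to S only through CIP priorities.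

Step 13
Reactants: 18 [(3S,4S,5R)-3-(acetyloxy)-2-[(2S)-5-(acetyloxy)pentan-2-yl]-4-ethynyl-5-hydroxycyclohex-1-en-1-yl]methyl 2-methylprop-2-enoate
Product: 19 [(3aS,4S,7aR)-4-(acetyloxy)-5-[(2S)-5-(acetyloxy)pentan-2-yl]-3-methylidene-2-oxo-2,3,3a,4,7,7a-hexahydro-1-benzofuran-6-yl]methyl 2-methylprop-2-enoate
Conditions: PdCl2 (5 mol %), thiourea (10 mol %), CO (1 atm), acetone, 50 °C
Reagents that add atoms: carbon monoxide, [C-]#[O+]
Why: In this carbonylative lactonization of a homopropargylic alcohol, divalent palladium forms an alkoxycarbonyl species at the free hydroxyl, syn exo-insertion of the alkyne and protonolysis give the α-methylene-γ-butyrolactone, and the trans ring fusion follows from the trans ethynyl and hydroxyl groups with no stereocentre touched.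

## Compound list

1 | (4R)-4-hydroxycyclopent-2-en-1-one | O=C1C=C[C@H](O)C1 | starting material
2 | (4R)-4-[(tert-butyldimethylsilyl)oxy]cyclopent-2-en-1-one | O=C1C=C[C@H](O[Si](C)(C)C(C)(C)C)C1 | intermediate
3 | lithium (trimethylsilyl)acetylide | [Li]C#C[Si](C)(C)C | starting material
4 | bromo[(trimethylsilyl)ethynyl]zinc | Br[Zn]C#C[Si](C)(C)C | intermediate (not isolated)
5 | tert-butyl(dimethyl){[(1R,2S)-4-[(trimethylsilyl)oxy]-2-[(trimethylsilyl)ethynyl]cyclopent-3-en-1-yl]oxy}silane (trimethylsilyl enol ether) | C[Si](C)(C)OC1=C[C@@H](C#C[Si](C)(C)C)[C@H](O[Si](C)(C)C(C)(C)C)C1 | intermediate (not isolated)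
6 | (2R,3R,4R)-4-[(tert-butyldimethylsilyl)oxy]-2-hydroxy-3-[(trimethylsilyl)ethynyl]cyclopentan-1-one | O=C1[C@H](O)[C@@H](C#C[Si](C)(C)C)[C@H](O[Si](C)(C)C(C)(C)C)C1 | intermediate
7 | (1S,2R,3R)-3-[(tert-butyldimethylsilyl)oxy]-5-oxo-2-[(trimethylsilyl)ethynyl]cyclopentyl acetate | O=C1[C@@H](OC(C)=O)[C@@H](C#C[Si](C)(C)C)[C@H](O[Si](C)(C)C(C)(C)C)C1 | intermediate
8 | ethyl diazoacetate | CCOC(=O)C=[N+]=[N-] | starting material
9 | ethyl (3S,4R,5R)-3-(acetyloxy)-5-[(tert-butyldimethylsilyl)oxy]-2-oxo-4-[(trimethylsilyl)ethynyl]cyclohexane-1-carboxylate (C1 epimers and enol) | CCOC(=O)C1C(=O)[C@@H](OC(C)=O)[C@@H](C#C[Si](C)(C)C)[C@H](O[Si](C)(C)C(C)(C)C)C1 | intermediate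
10 | ethyl (3S,4R,5R)-3-(acetyloxy)-5-[(tert-butyldimethylsilyl)oxy]-2-[(trifluoromethanesulfonyl)oxy]-4-[(trimethylsilyl)ethynyl]cyclohex-1-ene-1-carboxylate | CCOC(=O)C1=C(OS(=O)(=O)C(F)(F)F)[C@@H](OC(C)=O)[C@@H](C#C[Si](C)(C)C)[C@H](O[Si](C)(C)C(C)(C)C)C1 | intermediate
11 | (4R,5R,6S)-4-[(tert-butyldimethylsilyl)oxy]-6-hydroxy-2-(hydroxymethyl)-5-[(trimethylsilyl)ethynyl]cyclohex-1-en-1-yl trifluoromethanesulfonate | OCC1=C(OS(=O)(=O)C(F)(F)F)[C@@H](O)[C@@H](C#C[Si](C)(C)C)[C@H](O[Si](C)(C)C(C)(C)C)C1 | intermediate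
12 | [(3S,4R,5R)-5-[(tert-butyldimethylsilyl)oxy]-3-hydroxy-2-[(trifluoromethanesulfonyl)oxy]-4-[(trimethylsilyl)ethynyl]cyclohex-1-en-1-yl]methyl 2-methylprop-2-enoate | C=C(C)C(=O)OCC1=C(OS(=O)(=O)C(F)(F)F)[C@@H](O)[C@@H](C#C[Si](C)(C)C)[C@H](O[Si](C)(C)C(C)(C)C)C1 | intermediate
13 | pent-4-en-1-ol | C=CCCCO | starting material
14 | (4R)-4-(4,4,5,5-tetramethyl-1,3,2-dioxaborolan-2-yl)pentan-1-ol | C[C@H](CCCO)B1OC(C)(C)C(C)(C)O1 | intermediate
15 | potassium trifluoro[(2R)-5-hydroxypentan-2-yl]borate | [K+].C[C@H](CCCO)[B-](F)(F)F | intermediate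
16 | [(3S,4R,5R)-5-[(tert-butyldimethylsilyl)oxy]-3-hydroxy-2-[(2S)-5-hydroxypentan-2-yl]-4-[(trimethylsilyl)ethynyl]cyclohex-1-en-1-yl]methyl 2-methylprop-2-enoate | C=C(C)C(=O)OCC1=C([C@@H](C)CCCO)[C@@H](O)[C@@H](C#C[Si](C)(C)C)[C@H](O[Si](C)(C)C(C)(C)C)C1 | intermediate
17 | [(3S,4R,5R)-3-(acetyloxy)-2-[(2S)-5-(acetyloxy)pentan-2-yl]-5-[(tert-butyldimethylsilyl)oxy]-4-[(trimethylsilyl)ethynyl]cyclohex-1-en-1-yl]methyl 2-methylprop-2-enoate | C=C(C)C(=O)OCC1=C([C@@H](C)CCCOC(C)=O)[C@@H](OC(C)=O)[C@@H](C#C[Si](C)(C)C)[C@H](O[Si](C)(C)C(C)(C)C)C1 | intermediate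
18 | [(3S,4S,5R)-3-(acetyloxy)-2-[(2S)-5-(acetyloxy)pentan-2-yl]-4-ethynyl-5-hydroxycyclohex-1-en-1-yl]methyl 2-methylprop-2-enoate | C=C(C)C(=O)OCC1=C([C@@H](C)CCCOC(C)=O)[C@@H](OC(C)=O)[C@@H](C#C)[C@H](O)C1 | intermediate
19 | [(3aS,4S,7aR)-4-(acetyloxy)-5-[(2S)-5-(acetyloxy)pentan-2-yl]-3-methylidene-2-oxo-2,3,3a,4,7,7a-hexahydro-1-benzofuran-6-yl]methyl 2-methylprop-2-enoate | C=C(C)C(=O)OCC1=C([C@@H](C)CCCOC(C)=O)[C@@H](OC(C)=O)[C@H]2C(=C)C(=O)O[C@@H]2C1 | target

## Step count and risks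

Total: 13 steps. Longest linear sequence: 11 steps (steps 1–7 and 10–13); steps 8–9 make the side-chain boron reagent.

The three steps most likely to fail are steps 3, 4 and 10.

**Step 3 (Mitsunobu inversion next to the ketone).** The risk is epimerisation or low conversion at the hindered α-keto carbinol. The fallback avoids the inversion and sets out from 2 and the zinc reagent 4. The conjugate addition is run with t-BuMe2SiOTf in place of Me3SiOTf and gives the isolable tert-butyldimethylsilyl enol ether F1. Shi epoxidation (fructose-derived ketone catalyst of the antipode matched to the alkyne face, KHSO5, K2CO3 buffer, MeCN/dimethoxymethane/H2O, 0 °C) then delivers oxygen syn to the alkynyl group under reagent control and gives the (2S)-hydroxy ketone (2S,3R,4R)-4-[(tert-butyldimethylsilyl)oxy]-2-hydroxy-3-[(trimethylsilyl)ethynyl]cyclopentan-1-one F2. Acetylation (Ac2O, pyridine) returns to the route at 7.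

**Step 4 (ring expansion).** The risks are Lewis acid-induced loss of the β-silyloxy group and incomplete regiocontrol. The fallback sets out from 7 and 8 and separates addition from migration. Lithiated 8 (lithium diisopropylamide, THF, −78 °C) adds to the ketone to give the diazo alcohol ethyl 2-[(2S,3R,4R)-2-(acetyloxy)-4-[(tert-butyldimethylsilyl)oxy]-1-hydroxy-3-[(trimethylsilyl)ethynyl]cyclopentyl]-2-diazoacetate F3. Rh2(OAc)4 (1 mol %, CH2Cl2, rt) then forms the carbenoid, and 1,2-shift of the ring CH2 gives the β-keto ester, returning to the route at 9.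

**Step 10 (the new coupling).** The risks are slow transmetalation at the hindered triflate, isomerisation of the secondary alkyl group, and incomplete stereospecificity. The fallback uses known Negishi chemistry without stereocontrol at the side-chain centre and sets out from 13 and 12.
- Acetylation of 13 gives pent-4-en-1-yl acetate F4.
- Markovnikov hydroiodination (NaI, Me3SiCl, H2O, MeCN) gives racemic 4-iodopentyl acetate F5.
- Zinc insertion (Zn dust, LiCl, THF) gives [5-(acetyloxy)pentan-2-yl](iodo)zinc F6.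
- Negishi coupling with 12 (Pd(OAc)2, CPhos, THF/toluene, rt) gives a 1:1 pair of side-chain epimers, the (2S) epimer [(3S,4R,5R)-2-[(2S)-5-(acetyloxy)pentan-2-yl]-5-[(tert-butyldimethylsilyl)oxy]-3-hydroxy-4-[(trimethylsilyl)ethynyl]cyclohex-1-en-1-yl]methyl 2-methylprop-2-enoate F7 and its (2R) epimer F8, separated by preparative HPLC.
- Acetylation of F7 under the conditions of step 11 returns to the route at 17.

## Further compounds

F1 | step 3 | tert-butyl{[(1R,2S)-4-[(tert-butyldimethylsilyl)oxy]-2-[(trimethylsilyl)ethynyl]cyclopent-3-en-1-yl]oxy}dimethylsilane | CC(C)(C)[Si](C)(C)OC1=C[C@@H](C#C[Si](C)(C)C)[C@H](O[Si](C)(C)C(C)(C)C)C1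
F2 | step 3 | (2S,3R,4R)-4-[(tert-butyldimethylsilyl)oxy]-2-hydroxy-3-[(trimethylsilyl)ethynyl]cyclopentan-1-one | O=C1[C@@H](O)[C@@H](C#C[Si](C)(C)C)[C@H](O[Si](C)(C)C(C)(C)C)C1
F3 | step 4 | ethyl 2-[(2S,3R,4R)-2-(acetyloxy)-4-[(tert-butyldimethylsilyl)oxy]-1-hydroxy-3-[(trimethylsilyl)ethynyl]cyclopentyl]-2-diazoacetate (both C1 epimers) | CCOC(=O)C(=[N+]=[N-])C1(O)[C@@H](OC(C)=O)[C@@H](C#C[Si](C)(C)C)[C@H](O[Si](C)(C)C(C)(C)C)C1
F4 | step 10 | pent-4-en-1-yl acetate | C=CCCCOC(C)=O
F5 | step 10 | 4-iodopentyl acetate (racemic) | CC(I)CCCOC(C)=O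
F6 | step 10 | [5-(acetyloxy)pentan-2-yl](iodo)zinc (racemic) | CC([Zn]I)CCCOC(C)=O
F7 | step 10 | [(3S,4R,5R)-2-[(2S)-5-(acetyloxy)pentan-2-yl]-5-[(tert-butyldimethylsilyl)oxy]-3-hydroxy-4-[(trimethylsilyl)ethynyl]cyclohex-1-en-1-yl]methyl 2-methylprop-2-enoate | C=C(C)C(=O)OCC1=C([C@@H](C)CCCOC(C)=O)[C@@H](O)[C@@H](C#C[Si](C)(C)C)[C@H](O[Si](C)(C)C(C)(C)C)C1
F8 | step 10 | [(3S,4R,5R)-2-[(2R)-5-(acetyloxy)pentan-2-yl]-5-[(tert-butyldimethylsilyl)oxy]-3-hydroxy-4-[(trimethylsilyl)ethynyl]cyclohex-1-en-1-yl]methyl 2-methylprop-2-enoate | C=C(C)C(=O)OCC1=C([C@H](C)CCCOC(C)=O)[C@@H](O)[C@@H](C#C[Si](C)(C)C)[C@H](O[Si](C)(C)C(C)(C)C)C1
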